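**Retrosynthetic overview**
- Rings C (pyran) and D (furan) are opened together at the ketal carbon, giving a phenol, a primary alcohol and a methyl ketone. The ketal carbon and the ring-fusion CH are left to thermodynamic control, so only the CH(CH3) centre (Roche ester) and the lactone carbinol centre (propylene oxide) are bought.
- Key C–C disconnection: aryl C5–CH2. The CH2 is the β-carbon of the methyl ketone, delivered as a palladium homoenolate (ring-opened 1-methyl-2-alkylcyclopropanol) to a C5 aryl bromide; both carbons are acceptors in normal polarity.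
- The cyclopropanol comes from a Kulinkovich (ligand-exchange) cyclopropanation of EtOAc with a Roche-ester-derived terminal alkene.
- The aryl bromide comes from C5 bromination of 4-O-MOM-lasiodiplodin, made by Mitsunobu macrolactonisation (ring B, inversion) after lateral alkylation of an orsellinate-derived toluate dianion with (S)-8-iodooctan-2-ol.
- Ring order: A (arene, bought), then B (12-membered lactone), then fragment union, then C and D in one acid step.

Assumption: the cyclopropane centres of the cyclopropanol and the ketone α-carbon of the coupled products are carried as mixtures (left open in the SMILES), because that carbon is equilibrated in the last step; arene numbering is that of the resorcylate (C1 lactone carbonyl carbon, C2 OMe, C4 oxygen, C5 free CH, C6 chain).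

**Step 1**
Reactants: 1 (S)-propylene oxide; 2 1-bromo-5-chloropentane
Product: 4 (S)-8-chlorooctan-2-ol, via 5-chloropentylmagnesium bromide 3 (not isolated)
Conditions: Mg, THF, 35 °C; then 1, CuI (10 mol %), THF, −30 → 0 °C; dilute aq HCl
Reagents that add atoms: none
Why: Mg inserts into C–Br in preference to C–Cl, and the copper-catalysed Grignard epoxide opening attacks the unsubstituted carbon, so no bond to the stereocentre is touched and S is retained.

**Step 2**
Reactants: 4 (S)-8-chlorooctan-2-ol
Product: 5 (S)-8-iodooctan-2-ol
Conditions: NaI (3 equiv), acetone, reflux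
Reagents that add atoms: sodium iodide, [Na+].[I-]
Why: Finkelstein SN2 halide exchange at the primary carbon, driven by precipitation of NaCl; the remote carbinol centre is unaffected.

**Step 3**
Reactants: 6 methyl orsellinate (methyl 2,4-dihydroxy-6-methylbenzoate)
Product: 8 methyl 2-methoxy-4-(methoxymethoxy)-6-methylbenzoate, via 4-O-MOM monoether 7 (not isolated)
Conditions: K2CO3 (4 equiv), MOMCl (1.05 equiv), DMF, 0 °C → rt; then MeI (3 equiv), 50 °C
Reagents that add atoms: chloromethyl methyl ether, COCCl; iodomethane, CI
Why: Sequential Williamson etherification: the para hydroxyl is the more acidic and is not hydrogen-bonded to the ester, so it takes the single equivalent of MOMCl first, and the chelated ortho hydroxyl is then methylated under forcing conditions.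

**Step 4**
Reactants: 8 methyl 2-methoxy-4-(methoxymethoxy)-6-methylbenzoate
Product: 9 2-methoxy-4-(methoxymethoxy)-6-methylbenzoic acid
Conditions: KOH (5 equiv), DMSO–H2O 4:1, 90 °C; then 1 M HCl, 0 °C, to pH 3
Reagents that add atoms: potassium hydroxide, [K+].[OH-]
Why: Saponification of the hindered benzoate with poorly solvated hydroxide in DMSO; the MOM and methyl aryl ethers are base-stable and the MOM group survives a brief cold acidification.

**Step 5**
Reactants: 9 2-methoxy-4-(methoxymethoxy)-6-methylbenzoic acid; 5 (S)-8-iodooctan-2-ol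
Product: 12 2-[(8S)-8-hydroxynonyl]-6-methoxy-4-(methoxymethoxy)benzoic acid, via dilithiated toluate dianion 10 (not isolated), via lithium iodoalkoxide 11 (not isolated)
Conditions: 9, LiN(iPr)2 (2.2 equiv), THF, −78 → 0 °C; separately 5, LiN(iPr)2 (1.05 equiv), THF, −78 °C; combine at −78 °C, warm to 0 °C; cold 1 M HCl to pH 3
Reagents that add atoms: none
Why: Lateral (benzylic) lithiation of the o-toluate with the amide base gives the carboxylate-stabilised benzylic anion, which alkylates the primary iodide by SN2; the alcohol is masked as its alkoxide and its stereocentre is not involved.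

**Step 6**
Reactants: 12 2-[(8S)-8-hydroxynonyl]-6-methoxy-4-(methoxymethoxy)benzoic acid
Product: 13 4-O-MOM-(R)-lasiodiplodin
Conditions: PPh3 (3 equiv), DIAD (3 equiv), PhMe, slow addition of 12 to 0.005 M, rt
Reagents that add atoms: none
Why: Mitsunobu macrolactonisation: the alcohol is activated rather than the hindered 2,6-disubstituted acid, and the carboxylate displaces the oxyphosphonium group by SN2 with clean inversion (S → R) to close the 12-membered ring B.

**Step 7**
Reactants: 13 4-O-MOM-(R)-lasiodiplodin
Product: 14 5-bromo-4-O-MOM-(R)-lasiodiplodin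
Conditions: NBS (1.05 equiv), MeCN, 0 °C → rt, dark
Reagents that add atoms: N-bromosuccinimide, O=C1CCC(=O)N1Br
Why: Electrophilic aromatic bromination goes to C5, which is para to OMe and ortho to OMOM, whereas C3 lies between two alkoxy groups (the pattern seen when 3,5-dialkoxytoluenes brominate next to the alkyl group).

**Step 8**
Reactants: 15 methyl (R)-3-hydroxy-2-methylpropanoate ((R)-Roche ester)
Product: 16 methyl (R)-3-[(tert-butyldimethylsilyl)oxy]-2-methylpropanoate
Conditions: TBSCl (1.1 equiv), imidazole (1.5 equiv), CH2Cl2, rt
Reagents that add atoms: tert-butyldimethylsilyl chloride, CC(C)(C)[Si](C)(C)Cl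
Why: Standard imidazole-promoted silylation of the primary alcohol; the stereocentre is not touched.

**Step 9**
Reactants: 16 methyl (R)-3-[(tert-butyldimethylsilyl)oxy]-2-methylpropanoate
Product: 18 (S)-tert-butyldimethyl[(2-methylbut-3-en-1-yl)oxy]silane, via Roche aldehyde 17 (not isolated)
Conditions: iBu2AlH (1.1 equiv), CH2Cl2, −78 °C; then Ph3P=CH2 (from Ph3PCH3Br and KN(SiMe3)2, THF), −78 °C → rt; aq potassium sodium tartrate (KNaC4H4O6)
Reagents that add atoms: methyltriphenylphosphonium bromide, C[P+](c1ccccc1)(c1ccccc1)c1ccccc1.[Br-]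
Why: One-pot partial reduction and Wittig methylenation: the aluminium hemiacetal releases the epimerisable aldehyde only in the presence of the ylide, so the α-centre is carried through unchanged (the descriptor changes from R to S only because the priorities change).

**Step 10**
Reactants: 18 (S)-tert-butyldimethyl[(2-methylbut-3-en-1-yl)oxy]silane
Product: 19 2-[(2S)-1-[(tert-butyldimethylsilyl)oxy]propan-2-yl]-1-methylcyclopropan-1-ol
Conditions: EtOAc (2 equiv), ClTi(OiPr)3 (1.0 equiv), c-C6H11MgCl (4.5 equiv, added over 1 h), THF, rt
Reagents that add atoms: ethyl acetate, CCOC(C)=O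
Why: Kulinkovich cyclopropanation in the ligand-exchange mode: the titanacyclopropane formed from the cyclohexyl Grignard reagent exchanges its alkene for the terminal alkene of 18 and then adds twice to the acetate carbonyl; the two new ring centres need no control because one becomes the ketone carbon and the other is equilibrated in step 12.

**Step 11**
Reactants: 14 5-bromo-4-O-MOM-(R)-lasiodiplodin; 19 2-[(2S)-1-[(tert-butyldimethylsilyl)oxy]propan-2-yl]-1-methylcyclopropan-1-ol
Product: 20 4-O-MOM-(R)-lasiodiplodin carrying at C5 the (3S)-2-acetyl-4-[(tert-butyldimethylsilyl)oxy]-3-methylbutyl group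
Conditions: Pd(OAc)2 (10 mol %), XPhos (20 mol %), Cs2CO3 (2 equiv), 19 (1.5 equiv), PhMe, 80 °C
Reagents that add atoms: none
Why: Palladium-catalysed ring-opening cross-coupling of a cyclopropanol with an aryl bromide (palladium homoenolate arylation): oxidative addition of 14 to zerovalent palladium, alkoxide exchange and β-carbon elimination at the less substituted ring bond give a primary β-keto alkyl group on divalent palladium (the β-carbanion equivalent of the methyl ketone), and the bulky biaryl phosphine drives reductive elimination onto the aryl carbon ahead of β-hydride elimination, so the aryl–CH2 bond, the ketone and the whole side chain arrive in one operation.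

**Step 12**
Reactants: 20 4-O-MOM-(R)-lasiodiplodin carrying at C5 the (3S)-2-acetyl-4-[(tert-butyldimethylsilyl)oxy]-3-methylbutyl group
Product: 22 lasiodiplactone A, via keto diol 21 (not isolated)
Conditions: TsOH·H2O (0.2 equiv), MeOH, 50 °C; then evaporate, PhMe, 4 Å MS, 60 °C
Reagents that add atoms: none
Why: Acidic methanolysis removes the MOM and TBS groups, and the keto diol then closes by dehydrative ketalisation to rings C and D; the 5/6 fusion can only be cis, which fixes the ketal carbon, and reversible enol and enol-ether formation under the acid equilibrates the ring-fusion CH so that the benzylic CH2 ends trans to the Roche-derived methyl (methyl on the convex face), which is expected to be the thermodynamic arrangement and is the one in the target.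

**Compound list**
1 | (S)-propylene oxide | C[C@H]1CO1 | starting material
2 | 1-bromo-5-chloropentane | ClCCCCCBr | starting material
3 | 5-chloropentylmagnesium bromide | ClCCCCC[Mg]Br | intermediate (not isolated)
4 | (S)-8-chlorooctan-2-ol | C[C@H](O)CCCCCCCl | intermediate
5 | (S)-8-iodooctan-2-ol | C[C@H](O)CCCCCCI | intermediate
6 | methyl orsellinate (methyl 2,4-dihydroxy-6-methylbenzoate) | COC(=O)c1c(C)cc(O)cc1O | starting material
7 | methyl 2-hydroxy-4-(methoxymethoxy)-6-methylbenzoate | COCOc1cc(C)c(C(=O)OC)c(O)c1 | intermediate (not isolated)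
8 | methyl 2-methoxy-4-(methoxymethoxy)-6-methylbenzoate | COCOc1cc(C)c(C(=O)OC)c(OC)c1 | intermediate
9 | 2-methoxy-4-(methoxymethoxy)-6-methylbenzoic acid | COCOc1cc(C)c(C(=O)O)c(OC)c1 | intermediate
10 | dilithium salt of 9 deprotonated at CO2H and at the benzylic CH3 | COCOc1cc([CH2-])c(C([O-])=O)c(OC)c1.[Li+].[Li+] | intermediate (not isolated)
11 | lithium (S)-8-iodooctan-2-olate | C[C@H]([O-])CCCCCCI.[Li+] | intermediate (not isolated)
12 | 2-[(8S)-8-hydroxynonyl]-6-methoxy-4-(methoxymethoxy)benzoic acid | COCOc1cc(CCCCCCC[C@H](C)O)c(C(=O)O)c(OC)c1 | intermediate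
13 | 4-O-MOM-(R)-lasiodiplodin (12-membered lactone of the (8R)-hydroxy acid; 2-OMe, 4-OMOM) | COc1cc(OCOC)cc2c1C(=O)O[C@H](C)CCCCCCC2 | intermediate
14 | 5-bromo-4-O-MOM-(R)-lasiodiplodin (Br between OMOM and the chain) | COc1cc(OCOC)c(Br)c2c1C(=O)O[C@H](C)CCCCCCC2 | intermediate
15 | methyl (R)-3-hydroxy-2-methylpropanoate | COC(=O)[C@H](C)CO | starting material
16 | methyl (R)-3-[(tert-butyldimethylsilyl)oxy]-2-methylpropanoate | COC(=O)[C@H](C)CO[Si](C)(C)C(C)(C)C | intermediate
17 | (R)-3-[(tert-butyldimethylsilyl)oxy]-2-methylpropanal | O=C[C@H](C)CO[Si](C)(C)C(C)(C)C | intermediate (not isolated)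
18 | (S)-tert-butyldimethyl[(2-methylbut-3-en-1-yl)oxy]silane | C=C[C@H](C)CO[Si](C)(C)C(C)(C)C | intermediate
19 | 2-[(2S)-1-[(tert-butyldimethylsilyl)oxy]propan-2-yl]-1-methylcyclopropan-1-ol (ring diastereomers) | CC1(O)CC1[C@H](C)CO[Si](C)(C)C(C)(C)C | intermediate
20 | 13 carrying at C5 the (3S)-2-acetyl-4-[(tert-butyldimethylsilyl)oxy]-3-methylbutyl group (epimers at the acetyl-bearing carbon) | COc1cc(OCOC)c(CC(C(C)=O)[C@H](C)CO[Si](C)(C)C(C)(C)C)c2c1C(=O)O[C@H](C)CCCCCCC2 | intermediate
21 | (R)-lasiodiplodin carrying at C5 the (3S)-2-acetyl-4-hydroxy-3-methylbutyl group (keto diol) | COc1cc(O)c(CC(C(C)=O)[C@H](C)CO)c2c1C(=O)O[C@H](C)CCCCCCC2 | intermediate (not isolated)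
22 | lasiodiplactone A | COc1cc2c(c3c1C(=O)O[C@H](C)CCCCCCC3)C[C@H]1[C@H](C)CO[C@@]1(C)O2 | target

**Totals**
Total step count: 12. Longest linear sequence: 7 steps (6 → 8 → 9 → 12 → 13 → 14 → 20 → 22; steps 3, 4, 5, 6, 7, 11, 12).

**Three steps most likely to fail**

Step 11 (homoenolate arylation at a doubly ortho-substituted aryl bromide). The risk is that β-hydride elimination of the β-keto alkylpalladium species gives the enone and reduced arene instead of the coupled ketone. The fallback returns to normal polarity and sets out from 19 and 14. Compound 19 is opened on purpose by aerobic palladium catalysis (Pd(OAc)2 cat., pyridine, O2, PhMe, 80 °C) to the α-methylene ketone (4S)-5-[(tert-butyldimethylsilyl)oxy]-4-methyl-3-methylidenepentan-2-one F1. Bromide 14 is then added to F1 in a reductive Heck (conjugate hydroarylation) reaction (Pd(OAc)2, PPh3, HCO2Na, DMF, 80 °C), where the arylpalladium species attacks the enone β-carbon and formate reduces the resulting palladium enolate. This comes back to the route at 20.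

Step 10 (ligand-exchange Kulinkovich reaction on an α-branched terminal alkene). The risk is slow alkene exchange on titanium or erosion of the allylic centre. The fallback sets out from 18 and uses alkoxide-directed delivery instead of intermolecular exchange. Bu4NF in THF frees (S)-2-methylbut-3-en-1-ol F2. Its magnesium alkoxide binds titanium and undergoes the hydroxyl-directed Kulinkovich cyclopropanation of EtOAc (Ti(OiPr)4, c-C5H9MgCl, THF, rt) to give 2-[(2S)-1-hydroxypropan-2-yl]-1-methylcyclopropan-1-ol F3. Selective silylation of the primary hydroxyl (TBSCl, imidazole, CH2Cl2, 0 °C) comes back to the route at 19.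

Step 6 (Mitsunobu closure of the 12-membered ring). The risk is oligomerisation or elimination of the activated secondary alcohol. The fallback closes a C=C bond instead; it sets out from 9 and 1 and replaces steps 1, 2, 5 and 6.
- Epoxide 1 with but-3-enylmagnesium bromide and CuI (THF, −30 °C) gives (S)-hept-6-en-2-ol F4.
- Intermolecular Mitsunobu esterification of 9 with F4 (PPh3, DIAD, PhMe, inversion) gives (R)-hept-6-en-2-yl 2-methoxy-4-(methoxymethoxy)-6-methylbenzoate F5.
- Lateral lithiation (LiN(iPr)2, THF, −78 °C) and allyl bromide give (R)-hept-6-en-2-yl 2-(but-3-en-1-yl)-6-methoxy-4-(methoxymethoxy)benzoate F6.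
- Ring-closing metathesis (second-generation Grubbs catalyst, RuCl2(H2IMes)(PCy3)(=CHPh), CH2Cl2, 2 mM, 40 °C) gives the ring-unsaturated 4-O-MOM-(R)-lasiodiplodin (E/Z mixture) F7.
- Hydrogenation (H2, Pd/C, EtOAc) comes back to the route at 13.

**Further compounds**
F1 | step 11 | (4S)-5-[(tert-butyldimethylsilyl)oxy]-4-methyl-3-methylidenepentan-2-one | CC(=O)C(=C)[C@H](C)CO[Si](C)(C)C(C)(C)C
F2 | step 10 | (S)-2-methylbut-3-en-1-ol | C=C[C@H](C)CO
F3 | step 10 | 2-[(2S)-1-hydroxypropan-2-yl]-1-methylcyclopropan-1-ol | CC1(O)CC1[C@H](C)CO
F4 | step 6 | (S)-hept-6-en-2-ol | C=CCCC[C@H](C)O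
F5 | step 6 | (R)-hept-6-en-2-yl 2-methoxy-4-(methoxymethoxy)-6-methylbenzoate | C=CCCC[C@@H](C)OC(=O)c1c(C)cc(OCOC)cc1OC
F6 | step 6 | (R)-hept-6-en-2-yl 2-(but-3-en-1-yl)-6-methoxy-4-(methoxymethoxy)benzoate | C=CCCC[C@@H](C)OC(=O)c1c(CCC=C)cc(OCOC)cc1OC
F7 | step 6 | ring-unsaturated 4-O-MOM-(R)-lasiodiplodin (E/Z mixture) | COc1cc(OCOC)cc2c1C(=O)O[C@H](C)CCCC=CCC2
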